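The route rests on cutting the C2–C3 bond of ring D, the dihydrofuran fused to the propenol-bearing arene (ring E), back to an aryl benzyl ether that already carries the upper dihydrobenzofuran (rings B and C). C2–H of ring D is benzylic, alpha to O1 and para to the ether oxygen of ring B, hence unusually hydridic: a chiral dirhodium carbenoid generated at C3 inserts into it, closing ring D and setting C2 and C3 in one operation. The precursor is an ethyl aryldiazoacetate on ring E whose ortho oxygen bears the ring C benzyl group; the same tactic builds ring B earlier. One equilibration then turns both cis esters trans, and one reduction unveils all hydroxyl groups.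

Key step: step 9

Ring labels: A = 4-hydroxy-3-methoxyphenyl ring; B = upper dihydrofuran; C = its benzo ring; D = lower dihydrofuran; E = its benzo ring, which carries the propenol chain.

Assumption: with 2-(benzyloxy)aryl diazoacetates the (S)-configured N-phthaloyl-tert-leucinate dirhodium catalyst is taken to give the (2R)-cis ester, so the (R)-configured catalyst is used here; the mirror-image catalyst is equally accessible should the sense prove opposite.

Remark: any drift of the cis ester of ring B towards trans between steps 4 and 10 is harmless, because step 10 equilibrates C3 of both rings.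

Step 1
Reactants: 1 vanillyl alcohol (4-hydroxy-3-methoxybenzyl alcohol)
Product: 2 4-(hydroxymethyl)-2-methoxyphenyl pivalate
Conditions: NaOH (1.05 equiv), H2O–THF, 0 °C, then pivaloyl chloride (1.05 equiv)
Reagents that add atoms: pivaloyl chloride, CC(C)(C)C(=O)Cl
Why: Schotten–Baumann acylation, in which one equivalent of hydroxide ionises only the phenol, so the phenoxide should be acylated in preference to the neutral benzylic alcohol.

Step 2
Reactants: 2 4-(hydroxymethyl)-2-methoxyphenyl pivalate; 3 5-iodovanillin (4-hydroxy-3-iodo-5-methoxybenzaldehyde)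
Product: 4 4-[(4-formyl-2-iodo-6-methoxyphenoxy)methyl]-2-methoxyphenyl pivalate
Conditions: DIAD, PPh3, THF, 0 °C to rt
Reagents that add atoms: none
Why: Mitsunobu etherification, in which the acidic phenol of 3 displaces the activated primary benzylic alcohol under neutral conditions that spare aldehyde, iodide and pivalate.

Step 3
Reactants: 4 the iodo aldehyde ether; 5 ethyl diazoacetate
Product: 6 ethyl 2-diazo-2-[5-formyl-3-methoxy-2-({3-methoxy-4-(pivaloyloxy)benzyl}oxy)phenyl]acetate
Conditions: Pd(PPh3)4 (5 mol %), Ag2CO3 (0.5 equiv), Et3N, toluene, rt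
Reagents that add atoms: none
Why: Palladium-catalysed cross-coupling of an aryl iodide with the C–H bond of a diazoacetate (oxidative addition to zerovalent palladium, silver-assisted palladation of the diazo carbon, reductive elimination), which at room temperature should keep the diazo group intact and leave the aldehyde alone.

Step 4
Reactants: 6 the formyl aryldiazoacetate
Product: 7 ethyl (2S,3R)-5-formyl-7-methoxy-2-[3-methoxy-4-(pivaloyloxy)phenyl]-2,3-dihydrobenzofuran-3-carboxylate (2,3-cis)
Conditions: Rh2(R-PTTL)4 (dirhodium tetrakis[N-phthaloyl-(R)-tert-leucinate], 2 mol %), toluene (0.02 M), −60 °C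
Reagents that add atoms: none
Why: Enantioselective intramolecular 1,5-C–H insertion of a dirhodium carbenoid into the benzylic ether methylene closes ring B; the catalyst picks one methylene hydrogen and so sets C2 as S, the compact insertion transition state gives the cis ester (C3 R), and dilution and low temperature should keep the aldehyde from intercepting the carbenoid.

Step 5
Reactants: 7 the cis ester aldehyde
Product: 8 ethyl (2S,3R)-5-(hydroxymethyl)-7-methoxy-2-[3-methoxy-4-(pivaloyloxy)phenyl]-2,3-dihydrobenzofuran-3-carboxylate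
Conditions: NaBH4, EtOH–THF, 0 °C
Reagents that add atoms: none
Why: Chemoselective hydride reduction, in which NaBH4 at 0 °C should reduce the aryl aldehyde much faster than the ethyl ester or the hindered aryl pivalate.

Step 6
Reactants: 3 5-iodovanillin; 9 ethyl (triphenylphosphoranylidene)acetate
Product: 10 ethyl (E)-3-(4-hydroxy-3-iodo-5-methoxyphenyl)acrylate
Conditions: toluene, 80 °C
Reagents that add atoms: none
Why: Wittig olefination with a stabilised ylide, which tolerates the free phenol and should give the E-cinnamate under thermodynamic control of the oxaphosphetane.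

Step 7
Reactants: 8 the benzylic alcohol; 10 the iodo cinnamate phenol
Product: 11 ethyl (2S,3R)-5-{[4-((E)-3-ethoxy-3-oxoprop-1-enyl)-2-iodo-6-methoxyphenoxy]methyl}-7-methoxy-2-[3-methoxy-4-(pivaloyloxy)phenyl]-2,3-dihydrobenzofuran-3-carboxylate
Conditions: DIAD, PPh3, THF, 0 °C to rt
Reagents that add atoms: none
Why: Mitsunobu etherification of an electron-rich primary benzylic alcohol with an acidic phenol, neutral enough to leave the epimerisable cis ester, the cinnamate and the pivalate untouched.

Step 8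
Reactants: 11 the aryl iodide; 5 ethyl diazoacetate
Product: 12 ethyl (2S,3R)-5-{[2-(1-diazo-2-ethoxy-2-oxoethyl)-4-((E)-3-ethoxy-3-oxoprop-1-enyl)-6-methoxyphenoxy]methyl}-7-methoxy-2-[3-methoxy-4-(pivaloyloxy)phenyl]-2,3-dihydrobenzofuran-3-carboxylate
Conditions: Pd(PPh3)4 (5 mol %), Ag2CO3 (0.5 equiv), Et3N, toluene, rt
Reagents that add atoms: none
Why: The same palladium-catalysed aryl iodide/diazoacetate cross-coupling as in step 3, run at room temperature so that neither a Heck reaction at the cinnamate nor dipolar cycloaddition of the diazo group to it should compete.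

Step 9
Reactants: 12 the aryldiazoacetate on ring E
Product: 13 ethyl (2S,3R)-5-[(2S,3R)-3-(ethoxycarbonyl)-5-((E)-3-ethoxy-3-oxoprop-1-enyl)-7-methoxy-2,3-dihydrobenzofuran-2-yl]-7-methoxy-2-[3-methoxy-4-(pivaloyloxy)phenyl]-2,3-dihydrobenzofuran-3-carboxylate (both rings 2,3-cis)
Conditions: Rh2(R-PTTL)4 (2 mol %), toluene (0.02 M), 4 Å MS, −60 °C, slow addition of 12
Reagents that add atoms: none
Why: Loss of N2 from 12 at the dirhodium core gives a donor/acceptor carbenoid at the future C3 on ring E, which inserts into one hydrogen of the ArO–CH2–Ar methylene through a three-centre, hydride-transfer-like transition state and so forms the C2–C3 bond. The closest known reaction type is the enantioselective intramolecular C–H insertion of 2-(benzyloxy)aryl diazoacetates under chiral dirhodium tetracarboxylate catalysis, which gives cis-2-aryl-2,3-dihydrobenzofuran-3-carboxylates. Ring D is closed by a 1,5-insertion (carbenoid carbon, C3a, C7a, O1 and C2 make the five-membered ring), with only the C–C bond being formed. C2 is set as S by the catalyst, which picks one of the two methylene hydrogens, and C3 emerges R (2,3-cis) because ester and aryl group lie on the same side in the compact insertion transition state; this kinetic C3 configuration is corrected in step 10. The step needs site selectivity for this methylene over cyclopropanation of the alkene and over other C–H bonds, which the 1,5 geometry, the hydridic nature of this C–H (benzylic, next to O1, para to the ring B oxygen), the electron-poor cinnamate and high dilution should secure. Facial selectivity rests on the catalyst, since the centres of ring B are too remote to steer, and any leakage should appear as a separable diastereomer rather than as lost enantiopurity.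

Step 10
Reactants: 13 the cis,cis triester
Product: 14 ethyl (2S,3S)-5-[(2S,3S)-3-(ethoxycarbonyl)-5-((E)-3-ethoxy-3-oxoprop-1-enyl)-7-methoxy-2,3-dihydrobenzofuran-2-yl]-7-methoxy-2-[3-methoxy-4-(pivaloyloxy)phenyl]-2,3-dihydrobenzofuran-3-carboxylate (both rings 2,3-trans)
Conditions: DBU (3 equiv), MeCN, 40 °C
Reagents that add atoms: none
Why: Thermodynamic epimerisation through the ester enolates, in which DBU reversibly removes the two C3 hydrogens (alpha to an ester and benzylic) so that each ring should relax to the trans arrangement while C2 stays untouched and the aprotic amidine spares the aryl pivalate.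

Step 11
Reactants: 14 the trans,trans triester
Product: 15 4-[(2S,3R)-3-(hydroxymethyl)-5-{(2S,3R)-3-(hydroxymethyl)-5-[(E)-3-hydroxyprop-1-enyl]-7-methoxy-2,3-dihydrobenzofuran-2-yl}-7-methoxy-2,3-dihydrobenzofuran-2-yl]-2-methoxyphenol (target)
Conditions: i-Bu2AlH (12 equiv), toluene–THF, −78 to 0 °C; aqueous potassium sodium tartrate
Reagents that add atoms: none
Why: Hydride reduction with i-Bu2AlH should take the two saturated esters to hydroxymethyl groups and the cinnamate to the allylic alcohol by 1,2-reduction, and cleave the aryl pivalate in the same operation, with no stereocentre involved.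

Compound list
1 | vanillyl alcohol (4-hydroxy-3-methoxybenzyl alcohol) | COc1cc(CO)ccc1O | starting material
2 | 4-(hydroxymethyl)-2-methoxyphenyl pivalate | COc1cc(CO)ccc1OC(=O)C(C)(C)C | intermediate
3 | 5-iodovanillin (4-hydroxy-3-iodo-5-methoxybenzaldehyde) | COc1cc(C=O)cc(I)c1O | starting material
4 | 4-[(4-formyl-2-iodo-6-methoxyphenoxy)methyl]-2-methoxyphenyl pivalate | COc1cc(C=O)cc(I)c1OCc1ccc(OC(=O)C(C)(C)C)c(OC)c1 | intermediate
5 | ethyl diazoacetate | CCOC(=O)C=[N+]=[N-] | starting material
6 | ethyl 2-diazo-2-[5-formyl-3-methoxy-2-({3-methoxy-4-(pivaloyloxy)benzyl}oxy)phenyl]acetate | COc1cc(C=O)cc(C(=[N+]=[N-])C(=O)OCC)c1OCc1ccc(OC(=O)C(C)(C)C)c(OC)c1 | intermediate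
7 | ethyl (2S,3R)-5-formyl-7-methoxy-2-[3-methoxy-4-(pivaloyloxy)phenyl]-2,3-dihydrobenzofuran-3-carboxylate (cis) | COc1cc([C@H]2Oc3c(OC)cc(C=O)cc3[C@H]2C(=O)OCC)ccc1OC(=O)C(C)(C)C | intermediate
8 | ethyl (2S,3R)-5-(hydroxymethyl)-7-methoxy-2-[3-methoxy-4-(pivaloyloxy)phenyl]-2,3-dihydrobenzofuran-3-carboxylate (cis) | COc1cc([C@H]2Oc3c(OC)cc(CO)cc3[C@H]2C(=O)OCC)ccc1OC(=O)C(C)(C)C | intermediate
9 | ethyl (triphenylphosphoranylidene)acetate | CCOC(=O)C=P(c1ccccc1)(c1ccccc1)c1ccccc1 | starting material
10 | ethyl (E)-3-(4-hydroxy-3-iodo-5-methoxyphenyl)acrylate | CCOC(=O)/C=C/c1cc(I)c(O)c(OC)c1 | intermediate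
11 | ethyl (2S,3R)-5-{[4-((E)-3-ethoxy-3-oxoprop-1-enyl)-2-iodo-6-methoxyphenoxy]methyl}-7-methoxy-2-[3-methoxy-4-(pivaloyloxy)phenyl]-2,3-dihydrobenzofuran-3-carboxylate | COc1cc([C@H]2Oc3c(OC)cc(COc4c(I)cc(/C=C/C(=O)OCC)cc4OC)cc3[C@H]2C(=O)OCC)ccc1OC(=O)C(C)(C)C | intermediate
12 | ethyl (2S,3R)-5-{[2-(1-diazo-2-ethoxy-2-oxoethyl)-4-((E)-3-ethoxy-3-oxoprop-1-enyl)-6-methoxyphenoxy]methyl}-7-methoxy-2-[3-methoxy-4-(pivaloyloxy)phenyl]-2,3-dihydrobenzofuran-3-carboxylate | COc1cc([C@H]2Oc3c(OC)cc(COc4c(C(=[N+]=[N-])C(=O)OCC)cc(/C=C/C(=O)OCC)cc4OC)cc3[C@H]2C(=O)OCC)ccc1OC(=O)C(C)(C)C | intermediate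
13 | cis,cis triester: ethyl (2S,3R)-5-[(2S,3R)-3-(ethoxycarbonyl)-5-((E)-3-ethoxy-3-oxoprop-1-enyl)-7-methoxy-2,3-dihydrobenzofuran-2-yl]-7-methoxy-2-[3-methoxy-4-(pivaloyloxy)phenyl]-2,3-dihydrobenzofuran-3-carboxylate | COc1cc([C@H]2Oc3c(OC)cc([C@H]4Oc5c(OC)cc(/C=C/C(=O)OCC)cc5[C@H]4C(=O)OCC)cc3[C@H]2C(=O)OCC)ccc1OC(=O)C(C)(C)C | intermediate
14 | trans,trans triester: ethyl (2S,3S)-5-[(2S,3S)-3-(ethoxycarbonyl)-5-((E)-3-ethoxy-3-oxoprop-1-enyl)-7-methoxy-2,3-dihydrobenzofuran-2-yl]-7-methoxy-2-[3-methoxy-4-(pivaloyloxy)phenyl]-2,3-dihydrobenzofuran-3-carboxylate | COc1cc([C@H]2Oc3c(OC)cc([C@H]4Oc5c(OC)cc(/C=C/C(=O)OCC)cc5[C@@H]4C(=O)OCC)cc3[C@@H]2C(=O)OCC)ccc1OC(=O)C(C)(C)C | intermediate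
15 | 4-[(2S,3R)-3-(hydroxymethyl)-5-{(2S,3R)-3-(hydroxymethyl)-5-[(E)-3-hydroxyprop-1-enyl]-7-methoxy-2,3-dihydrobenzofuran-2-yl}-7-methoxy-2,3-dihydrobenzofuran-2-yl]-2-methoxyphenol | COc1cc([C@H]2Oc3c(OC)cc([C@H]4Oc5c(OC)cc(/C=C/CO)cc5[C@@H]4CO)cc3[C@@H]2CO)ccc1O | target

Total step count: 11. Longest linear sequence: 10 steps (steps 1–5 and 7–11, from vanillyl alcohol); step 6 is a one-step branch.

Steps most likely to fail

1. Step 9. Facial selectivity that rests on the catalyst alone may be insufficient next to the bulky, already chiral rings B and C, and carbenoid dimerisation may compete at the dilution needed. The fallback moves stereocontrol to a covalently bound lactamide auxiliary, a variant of this insertion that should favour the trans ester of ring D directly. Ethyl (S)-lactate is heated with pyrrolidine to give (S)-2-hydroxy-1-(pyrrolidin-1-yl)propan-1-one F1. This is acylated with bromoacetyl bromide (pyridine, CH2Cl2) to the bromoacetate F2 and converted with N,N'-ditosylhydrazine and DBU into the lactamide diazoacetate F3. Setting out from iodide 11, coupling with F3 under the conditions of step 8 gives the auxiliary-bearing aryldiazoacetate F4. Rh2(DOSP)4 (dirhodium tetrakis[N-(4-dodecylphenylsulfonyl)prolinate]; enantiomer chosen to match the auxiliary) in CH2Cl2 should then give, by double stereodifferentiation, the ring D trans ester F5; the antipodal auxiliary would be taken if this pairing favours the other C2 configuration. DBU equilibration of the remaining cis ester on ring B gives the all-trans compound F6. Reduction with i-Bu2AlH as in step 11 cleaves the auxiliary ester, the ethyl esters and the pivalate, and the route is rejoined at 15.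

2. Step 10. The enolate at C3 of ring D may expel the ring E phenoxide, which the para acrylate makes a better leaving group; ring opening and reclosure would erode C2, and incomplete equilibration is the other possible failure. The fallback equilibrates before the acrylate exists. 4-Bromo-2-methoxyphenol is iodinated (NIS, TsOH, MeCN) to 4-bromo-2-iodo-6-methoxyphenol F7. Setting out from alcohol 8, Mitsunobu reaction with F7 gives the bromo iodo ether F8. Iodide-selective coupling with 5 under the conditions of step 8 gives the bromo aryldiazoacetate F9, Rh2(R-PTTL)4 gives the cis,cis bromide F10, and DBU gives the trans,trans bromide F11. A Heck reaction with ethyl acrylate (Pd(OAc)2, P(o-tol)3, Et3N, DMF, 90 °C) then installs the E-cinnamate, and the route is rejoined at 14.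

3. Step 8. Oxidative addition next to the bulky benzyloxy group may be slow, so that palladium-induced loss of N2 from 5 and carbene dimerisation take over. The fallback forms the C–C bond first and the diazo group afterwards. Setting out from iodide 11, coupling with the Reformatsky reagent BrZnCH2CO2Et (Pd2(dba)3, XPhos, THF, 50 °C) gives the ethyl arylacetate F12. Regitz diazo transfer (4-acetamidobenzenesulfonyl azide, DBU, MeCN, 0 °C to rt) then rejoins the route at 12.

Further compounds
F1 | step 9 | (S)-2-hydroxy-1-(pyrrolidin-1-yl)propan-1-one | C[C@H](O)C(=O)N1CCCC1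
F2 | step 9 | (S)-1-oxo-1-(pyrrolidin-1-yl)propan-2-yl 2-bromoacetate | C[C@H](OC(=O)CBr)C(=O)N1CCCC1
F3 | step 9 | (S)-1-oxo-1-(pyrrolidin-1-yl)propan-2-yl 2-diazoacetate | C[C@H](OC(=O)C=[N+]=[N-])C(=O)N1CCCC1
F4 | step 9 | aryldiazoacetate of 12 with the (S)-lactamide ester in place of the ethyl ester at the diazo carbon | COc1cc([C@H]2Oc3c(OC)cc(COc4c(C(=[N+]=[N-])C(=O)O[C@@H](C)C(=O)N5CCCC5)cc(/C=C/C(=O)OCC)cc4OC)cc3[C@H]2C(=O)OCC)ccc1OC(=O)C(C)(C)C
F5 | step 9 | ring D (2S,3S)-trans lactamide ester, ring B (2S,3R)-cis ethyl ester | COc1cc([C@H]2Oc3c(OC)cc([C@H]4Oc5c(OC)cc(/C=C/C(=O)OCC)cc5[C@@H]4C(=O)O[C@@H](C)C(=O)N6CCCC6)cc3[C@H]2C(=O)OCC)ccc1OC(=O)C(C)(C)C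
F6 | step 9 | ring D (2S,3S)-trans lactamide ester, ring B (2S,3S)-trans ethyl ester | COc1cc([C@H]2Oc3c(OC)cc([C@H]4Oc5c(OC)cc(/C=C/C(=O)OCC)cc5[C@@H]4C(=O)O[C@@H](C)C(=O)N6CCCC6)cc3[C@@H]2C(=O)OCC)ccc1OC(=O)C(C)(C)C
F7 | step 10 | 4-bromo-2-iodo-6-methoxyphenol | COc1cc(Br)cc(I)c1O
F8 | step 10 | ethyl (2S,3R)-5-[(4-bromo-2-iodo-6-methoxyphenoxy)methyl]-7-methoxy-2-[3-methoxy-4-(pivaloyloxy)phenyl]-2,3-dihydrobenzofuran-3-carboxylate | COc1cc([C@H]2Oc3c(OC)cc(COc4c(I)cc(Br)cc4OC)cc3[C@H]2C(=O)OCC)ccc1OC(=O)C(C)(C)C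
F9 | step 10 | ethyl (2S,3R)-5-{[4-bromo-2-(1-diazo-2-ethoxy-2-oxoethyl)-6-methoxyphenoxy]methyl}-7-methoxy-2-[3-methoxy-4-(pivaloyloxy)phenyl]-2,3-dihydrobenzofuran-3-carboxylate | COc1cc([C@H]2Oc3c(OC)cc(COc4c(C(=[N+]=[N-])C(=O)OCC)cc(Br)cc4OC)cc3[C@H]2C(=O)OCC)ccc1OC(=O)C(C)(C)C
F10 | step 10 | cis,cis bromide: ethyl (2S,3R)-5-[(2S,3R)-5-bromo-3-(ethoxycarbonyl)-7-methoxy-2,3-dihydrobenzofuran-2-yl]-7-methoxy-2-[3-methoxy-4-(pivaloyloxy)phenyl]-2,3-dihydrobenzofuran-3-carboxylate | COc1cc([C@H]2Oc3c(OC)cc([C@H]4Oc5c(OC)cc(Br)cc5[C@H]4C(=O)OCC)cc3[C@H]2C(=O)OCC)ccc1OC(=O)C(C)(C)C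
F11 | step 10 | trans,trans bromide: ethyl (2S,3S)-5-[(2S,3S)-5-bromo-3-(ethoxycarbonyl)-7-methoxy-2,3-dihydrobenzofuran-2-yl]-7-methoxy-2-[3-methoxy-4-(pivaloyloxy)phenyl]-2,3-dihydrobenzofuran-3-carboxylate | COc1cc([C@H]2Oc3c(OC)cc([C@H]4Oc5c(OC)cc(Br)cc5[C@@H]4C(=O)OCC)cc3[C@@H]2C(=O)OCC)ccc1OC(=O)C(C)(C)C
F12 | step 8 | ethyl (2S,3R)-5-{[2-(2-ethoxy-2-oxoethyl)-4-((E)-3-ethoxy-3-oxoprop-1-enyl)-6-methoxyphenoxy]methyl}-7-methoxy-2-[3-methoxy-4-(pivaloyloxy)phenyl]-2,3-dihydrobenzofuran-3-carboxylate | COc1cc([C@H]2Oc3c(OC)cc(COc4c(CC(=O)OCC)cc(/C=C/C(=O)OCC)cc4OC)cc3[C@H]2C(=O)OCC)ccc1OC(=O)C(C)(C)C
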